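**Retrosynthetic overview**
1. The C5–C6 bond of the hydrindanone is the aldol bond of the β-hydroxy ketone C4(=O)–C5–C6(OH). The ring C3a–C4–C5–C6–C7–C7a is therefore made by inserting C5–C6 into the C4–C7 bond of the cyclobutane C3a–C4–C7–C7a of a bicyclo[3.2.0]heptane (four- to six-membered ring enlargement).
2. The enabling feature is the 1,5-relationship C4=O / C6–O across the two methyl-bearing quaternary ring-fusion carbons C3a/C7a: C4 (carbinol) and C7 (acyl-bearing) of a strained cyclobutanol are a retro-aldol pair.
3. The key-step precursor 25 is assembled in one flask from three components: cyclobutanone 8, aldehyde 16 (aldol at the cyclobutanone CH2) and the alkenylcerium from 20 (addition to C=O). Its diastereomer mixture converges in the key step.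
4. Ring order: cyclopentane and cyclobutane together first (auxiliary-controlled intramolecular keteniminium–alkene [2+2], setting both quaternary centres), cyclohexanone last.
5. The E-trisubstituted alkene and arene come from Negishi carboalumination/benzyl coupling; the arene comes from 4-methoxy-2-methylphenol by a Mannich reaction; global desilylation ends the route.

Key step: step 12

The enantiomers of the auxiliary (step 3) and of the ligand (step 12) that lead to 8 and 28, respectively, are chosen by trial; both pyrrolidine and ligand are commercial as either enantiomer.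

**Step 1**
Reactants: 1 propanoyl chloride; 2 trans-2,5-dimethylpyrrolidine (enantiomer chosen for the configuration of 8)
Product: 3 1-(trans-2,5-dimethylpyrrolidin-1-yl)propan-1-one
Conditions: Et3N, CH2Cl2, 0 °C to rt
Reagents that add atoms: none
Why: N-acylation of the C2-symmetric secondary amine by the acid chloride (Schotten–Baumann-type amide formation) installs the chiral auxiliary without touching its stereocentres.

**Step 2**
Reactants: 3 1-(trans-2,5-dimethylpyrrolidin-1-yl)propan-1-one; 4 5-bromo-2-methylpent-1-ene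
Product: 5 1-(trans-2,5-dimethylpyrrolidin-1-yl)-2,6-dimethylhept-6-en-1-one
Conditions: LiN(iPr)2, LiCl, THF, −78 to 0 °C
Reagents that add atoms: none
Why: SN2 alkylation of the amide lithium enolate by the primary bromide joins all carbons of the future bicycle, and the configuration of the new α-carbon is immaterial because that carbon becomes sp2 in the next step.

**Step 3**
Reactants: 5 1-(trans-2,5-dimethylpyrrolidin-1-yl)-2,6-dimethylhept-6-en-1-one
Product: 8 (1R,5R)-1,5-dimethylbicyclo[3.2.0]heptan-6-one, via keteniminium triflate 6 (not isolated), via cyclobutaniminium triflate 7 (not isolated)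
Conditions: Tf2O, 2,4,6-collidine, ClCH2CH2Cl, 0 to 80 °C; then H2O, 60 °C; aq NaHCO3
Reagents that add atoms: water (O)
Why: O-triflation and α-deprotonation give a tetrasubstituted keteniminium ion that undergoes intramolecular [2+2] cycloaddition with the 1,1-disubstituted alkene (the tertiary cation-like terminus enforces the fused bicyclo[3.2.0] regiochemistry), the C2-symmetric pyrrolidine shielding one face of the prochiral keteniminium carbon so that both cis quaternary centres are set together, and hydrolysis of the iminium releases ketone and auxiliary.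

**Step 4**
Reactants: 9 4-methoxy-2-methylphenol
Product: 10 2-[(dimethylamino)methyl]-4-methoxy-6-methylphenol
Conditions: aq Me2NH, aq CH2O, EtOH, reflux
Reagents that add atoms: formaldehyde (C=O); dimethylamine (CNC)
Why: The phenolic Mannich reaction goes ortho to the hydroxyl group, and the only free ortho position is C6 because C2 carries the methyl and C4 the methoxy group.

**Step 5**
Reactants: 10 2-[(dimethylamino)methyl]-4-methoxy-6-methylphenol
Product: 11 1-{2-[(tert-butyldimethylsilyl)oxy]-5-methoxy-3-methylphenyl}-N,N-dimethylmethanamine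
Conditions: tert-butyldimethylsilyl chloride, imidazole, DMF, rt
Reagents that add atoms: tert-butyldimethylsilyl chloride (CC(C)(C)[Si](C)(C)Cl)
Why: Silylation of the phenol masks the acidic O–H for the organometallic steps with a group that fluoride removes at the end.

**Step 6**
Reactants: 11 1-{2-[(tert-butyldimethylsilyl)oxy]-5-methoxy-3-methylphenyl}-N,N-dimethylmethanamine
Product: 12 tert-butyl[2-(chloromethyl)-4-methoxy-6-methylphenoxy]dimethylsilane
Conditions: ClCO2Et, CH2Cl2, 0 °C to rt
Reagents that add atoms: ethyl chloroformate (CCOC(=O)Cl)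
Why: N-acylation by the chloroformate and chloride attack at the activated benzylic carbon of the acylammonium salt (von Braun-type dealkylation) give the benzyl chloride without a benzylic alkoxide that could take over the aryl silyl group.

**Step 7**
Reactants: 13 but-3-yn-1-ol; 12 tert-butyl[2-(chloromethyl)-4-methoxy-6-methylphenoxy]dimethylsilane
Product: 15 (3E)-5-{2-[(tert-butyldimethylsilyl)oxy]-5-methoxy-3-methylphenyl}-3-methylpent-3-en-1-ol, via alkenylalane 14 (not isolated)
Conditions: Me3Al, Cp2ZrCl2 (cat.), CH2Cl2, 0 °C to rt; then 12, Pd(PPh3)4 (cat.), THF, rt; aq work-up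
Reagents that add atoms: trimethylaluminium (C[Al](C)C)
Why: Zirconium-catalysed syn-carboalumination (Negishi carboalumination) puts methyl on the internal and aluminium on the terminal alkyne carbon, and the (E)-alkenylalane couples with the benzylic chloride under Pd(PPh3)4 catalysis with retention, which fixes the E-trisubstituted alkene.

**Step 8**
Reactants: 15 (3E)-5-{2-[(tert-butyldimethylsilyl)oxy]-5-methoxy-3-methylphenyl}-3-methylpent-3-en-1-ol
Product: 16 (3E)-5-{2-[(tert-butyldimethylsilyl)oxy]-5-methoxy-3-methylphenyl}-3-methylpent-3-enal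
Conditions: DMP (1,1,1-triacetoxy-1,1-dihydro-1,2-benziodoxol-3(1H)-one), NaHCO3, CH2Cl2, 0 °C; used crude at once
Reagents that add atoms: none
Why: Buffered periodinane oxidation stops at the aldehyde and is mild enough to leave the β,γ-double bond out of conjugation.

**Step 9**
Reactants: 17 2-methylbut-3-yn-2-ol
Product: 18 triethyl[(2-methylbut-3-yn-2-yl)oxy]silane
Conditions: Et3SiCl, imidazole, DMAP (cat.), DMF, rt
Reagents that add atoms: chlorotriethylsilane (CC[Si](Cl)(CC)CC)
Why: Silylation protects the tertiary alcohol that will become the side-chain hydroxyl against the alkyllithium and hydride reagents to come.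

**Step 10**
Reactants: 18 triethyl[(2-methylbut-3-yn-2-yl)oxy]silane
Product: 20 triethyl{[(3E)-4-iodo-2-methylbut-3-en-2-yl]oxy}silane, via alkenylzirconocene chloride 19 (not isolated)
Conditions: Cp2Zr(H)Cl, THF, rt; then I2, 0 °C
Reagents that add atoms: iodine (II)
Why: Hydrozirconation adds H and Zr syn with zirconium at the unhindered terminus, and iodinolysis with retention gives the (E)-alkenyl iodide.

**Step 11**
Reactants: 8 (1R,5R)-1,5-dimethylbicyclo[3.2.0]heptan-6-one; 16 (3E)-5-{2-[(tert-butyldimethylsilyl)oxy]-5-methoxy-3-methylphenyl}-3-methylpent-3-enal; 20 triethyl{[(3E)-4-iodo-2-methylbut-3-en-2-yl]oxy}silane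
Product: 25 cyclobutane-1,3-diol (diastereomer mixture; full name in the compound list), via lithium enolate 21 (not isolated), via lithium aldolate 22 (not isolated), via alkenyllithium 23 (not isolated), via alkenylcerium dichloride 24 (not isolated)
Conditions: 8, LiN(iPr)2, THF, −78 °C; 16, −78 °C; then 24 [from 20, t-BuLi (2 equiv), Et2O, −78 °C; CeCl3, THF, −78 °C], −78 to −40 °C; aq NH4Cl
Reagents that add atoms: none
Why: The cyclobutanone can enolise only toward its CH2 group, so the lithium enolate adds to the aldehyde (aldol addition) and the weakly basic alkenylcerium then adds to the strained, chelated ketone of the aldolate, the three new stereocentres being left uncontrolled because all are erased in step 12.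

**Step 12**
Reactants: 25 cyclobutane-1,3-diol (diastereomer mixture)
Product: 28 (3aR,5R,6R,7aR)-bis-silyl ether of the target (full name in the compound list), via 2-acylcyclobutanol 26 (not isolated), via ene-dione 27 (not isolated)
Conditions: DMP, NaHCO3, CH2Cl2, 0 °C to rt; filtration through MgSiO3 and solvent exchange to toluene without isolation; then Cu(OAc)2·H2O (5 mol %), DTBM-SEGPHOS (5 mol %; the enantiomer that gives 5R,6R), (EtO)2MeSiH, toluene, −20 °C; pH 7 buffer
Reagents that add atoms: none
Why: Oxidation of the secondary carbinol gives β-hydroxy ketone 26, whose cyclobutane bond between the carbinol carbon and the acyl-bearing carbon breaks by strain-driven retro-aldol to ene-dione 27; the ligated CuH then adds hydride to the enone β-carbon and the copper (Z)-enolate adds to the other ketone. The closest known reactions are the De Mayo-type retro-aldol fragmentation of 2-acylcyclobutanols and the CuH-catalysed asymmetric reductive aldol cyclisation of keto-enones. The ring closes in the 6-(enolendo)-exo-trig mode and holds all four cyclobutane carbons (C3a, C4, C7, C7a) plus C5 and C6, so the net event is a two-carbon ring enlargement. The (Z)-enolate reacting through a copper-chelated chair places the forming C6–O bond axial and the C5 side chain equatorial, which gives the required cis relation of 6-OH and the 5-substituent (C5 can also epimerise to this equatorial arrangement). How C5/C6 relate to C3a/C7a is left to the chiral bisphosphine on copper, because the ring fusion (methyl against ring CH2 on each carbon) gives almost no bias of its own. The step needs an enolate at C5 only and no base, since the CH2 between the other carbonyl and the trisubstituted alkene is more acidic and would let the alkene move into conjugation; forming the enolate by hydride addition to the enone under neutral conditions secures this, and every diastereomer of 25 funnels through the one ene-dione 27.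

**Step 13**
Reactants: 28 (3aR,5R,6R,7aR)-bis-silyl ether of the target
Product: 29 (3aR,5R,6R,7aR)-6-hydroxy-6-[(2E)-4-(2-hydroxy-5-methoxy-3-methylphenyl)-2-methylbut-2-en-1-yl]-5-(2-hydroxy-2-methylpropyl)-3a,7a-dimethyloctahydro-4H-inden-4-one
Conditions: HF·pyridine, pyridine, THF, 0 °C to rt
Reagents that add atoms: none
Why: Buffered fluoride cleaves the aryl and the tertiary silyl ether in one operation under conditions too mild for retro-aldol or dehydration of the β-hydroxy ketone.

**Compound list**
1 | propanoyl chloride | CCC(=O)Cl | starting material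
2 | trans-2,5-dimethylpyrrolidine (enantiopure; auxiliary stereocentres left unspecified in the SMILES of 2, 3 and 5–7) | CC1CCC(C)N1 | starting material
3 | 1-(trans-2,5-dimethylpyrrolidin-1-yl)propan-1-one | CCC(=O)N1C(C)CCC1C | intermediate
4 | 5-bromo-2-methylpent-1-ene | C=C(C)CCCBr | starting material
5 | 1-(trans-2,5-dimethylpyrrolidin-1-yl)-2,6-dimethylhept-6-en-1-one (either C2 epimer or both) | CC(CCCC(C)=C)C(=O)N1C(C)CCC1C | intermediate
6 | trans-1-(2,6-dimethylhepta-1,6-dien-1-ylidene)-2,5-dimethylpyrrolidin-1-ium triflate (keteniminium triflate) | CC(CCCC(C)=C)=C=[N+]1C(C)CCC1C.[O-]S(=O)(=O)C(F)(F)F | intermediate (not isolated)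
7 | trans-1-[(1R,5R)-1,5-dimethylbicyclo[3.2.0]heptan-6-ylidene]-2,5-dimethylpyrrolidin-1-ium triflate (cyclobutaniminium triflate) | C1[C@@]2(C)CCC[C@@]2(C)C1=[N+]3C(C)CCC3C.[O-]S(=O)(=O)C(F)(F)F | intermediate (not isolated)
8 | (1R,5R)-1,5-dimethylbicyclo[3.2.0]heptan-6-one (cis-fused) | C1[C@@]2(C)CCC[C@@]2(C)C1=O | intermediate
9 | 4-methoxy-2-methylphenol | COc1ccc(O)c(C)c1 | starting material
10 | 2-[(dimethylamino)methyl]-4-methoxy-6-methylphenol | COc1cc(C)c(O)c(CN(C)C)c1 | intermediate
11 | 1-{2-[(tert-butyldimethylsilyl)oxy]-5-methoxy-3-methylphenyl}-N,N-dimethylmethanamine | COc1cc(C)c(O[Si](C)(C)C(C)(C)C)c(CN(C)C)c1 | intermediate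
12 | tert-butyl[2-(chloromethyl)-4-methoxy-6-methylphenoxy]dimethylsilane | COc1cc(C)c(O[Si](C)(C)C(C)(C)C)c(CCl)c1 | intermediate
13 | but-3-yn-1-ol | C#CCCO | starting material
14 | {[(3E)-4-(dimethylalumanyl)-3-methylbut-3-en-1-yl]oxy}dimethylalumane (alkenylalane) | C[Al](C)/C=C(\C)CCO[Al](C)C | intermediate (not isolated)
15 | (3E)-5-{2-[(tert-butyldimethylsilyl)oxy]-5-methoxy-3-methylphenyl}-3-methylpent-3-en-1-ol | OCC/C(C)=C/Cc1cc(OC)cc(C)c1O[Si](C)(C)C(C)(C)C | intermediate
16 | (3E)-5-{2-[(tert-butyldimethylsilyl)oxy]-5-methoxy-3-methylphenyl}-3-methylpent-3-enal | O=CC/C(C)=C/Cc1cc(OC)cc(C)c1O[Si](C)(C)C(C)(C)C | intermediate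
17 | 2-methylbut-3-yn-2-ol | CC(C)(O)C#C | starting material
18 | triethyl[(2-methylbut-3-yn-2-yl)oxy]silane | CC[Si](CC)(CC)OC(C)(C)C#C | intermediate
19 | chlorobis(cyclopentadienyl)[(1E)-3-methyl-3-(triethylsilyloxy)but-1-en-1-yl]zirconium (alkenylzirconocene chloride) | CC[Si](CC)(CC)OC(C)(C)/C=C/[Zr](Cl)(C1C=CC=C1)C1C=CC=C1 | intermediate (not isolated)
20 | triethyl{[(3E)-4-iodo-2-methylbut-3-en-2-yl]oxy}silane | CC[Si](CC)(CC)OC(C)(C)/C=C/I | intermediate
21 | lithium 1,5-dimethylbicyclo[3.2.0]hept-6-en-6-olate, ring fusion as in 8 (lithium enolate) | C1[C@@]2(C)CCC[C@@]2(C)C=1O[Li] | intermediate (not isolated)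
22 | lithium alkoxide of (1R,5R)-7-[(3E)-5-{2-[(tert-butyldimethylsilyl)oxy]-5-methoxy-3-methylphenyl}-1-hydroxy-3-methylpent-3-en-1-yl]-1,5-dimethylbicyclo[3.2.0]heptan-6-one, mixture at C7 and the carbinol carbon (lithium aldolate) | C1(C(O[Li])C/C(C)=C/Cc3cc(OC)cc(C)c3O[Si](C)(C)C(C)(C)C)[C@@]2(C)CCC[C@@]2(C)C1=O | intermediate (not isolated)
23 | [(1E)-3-methyl-3-(triethylsilyloxy)but-1-en-1-yl]lithium (alkenyllithium) | CC[Si](CC)(CC)OC(C)(C)/C=C/[Li] | intermediate (not isolated)
24 | dichloro[(1E)-3-methyl-3-(triethylsilyloxy)but-1-en-1-yl]cerium (alkenylcerium dichloride) | CC[Si](CC)(CC)OC(C)(C)/C=C/[Ce](Cl)Cl | intermediate (not isolated)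
25 | (1R,5R)-7-[(3E)-5-{2-[(tert-butyldimethylsilyl)oxy]-5-methoxy-3-methylphenyl}-1-hydroxy-3-methylpent-3-en-1-yl]-1,5-dimethyl-6-[(1E)-3-methyl-3-(triethylsilyloxy)but-1-en-1-yl]bicyclo[3.2.0]heptan-6-ol, mixture of diastereomers at C6, C7 and the side-chain carbinol | C1(C(O)C/C(C)=C/Cc3cc(OC)cc(C)c3O[Si](C)(C)C(C)(C)C)[C@@]2(C)CCC[C@@]2(C)C1(O)/C=C/C(C)(C)O[Si](CC)(CC)CC | intermediate
26 | (3E)-5-{2-[(tert-butyldimethylsilyl)oxy]-5-methoxy-3-methylphenyl}-1-{(1R,5R)-6-hydroxy-1,5-dimethyl-6-[(1E)-3-methyl-3-(triethylsilyloxy)but-1-en-1-yl]bicyclo[3.2.0]heptan-7-yl}-3-methylpent-3-en-1-one, mixture at C6 and C7 (2-acylcyclobutanol) | C1(C(=O)C/C(C)=C/Cc3cc(OC)cc(C)c3O[Si](C)(C)C(C)(C)C)[C@@]2(C)CCC[C@@]2(C)C1(O)/C=C/C(C)(C)O[Si](CC)(CC)CC | intermediate (not isolated)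
27 | (2E)-1-[(1R,2R)-2-{(4E)-6-[2-(tert-butyldimethylsilyloxy)-5-methoxy-3-methylphenyl]-4-methyl-2-oxohex-4-en-1-yl}-1,2-dimethylcyclopentyl]-4-methyl-4-(triethylsilyloxy)pent-2-en-1-one (ene-dione; the two chains cis) | C[C@]1(CC(=O)C/C(C)=C/Cc2cc(OC)cc(C)c2O[Si](C)(C)C(C)(C)C)CCC[C@@]1(C)C(=O)/C=C/C(C)(C)O[Si](CC)(CC)CC | intermediate (not isolated)
28 | (3aR,5R,6R,7aR)-6-[(2E)-4-{2-[(tert-butyldimethylsilyl)oxy]-5-methoxy-3-methylphenyl}-2-methylbut-2-en-1-yl]-6-hydroxy-3a,7a-dimethyl-5-[2-methyl-2-(triethylsilyloxy)propyl]octahydro-4H-inden-4-one | COc1cc(C)c(O[Si](C)(C)C(C)(C)C)c(C/C=C(\C)C[C@@]2(O)C[C@@]3(C)CCC[C@@]3(C)C(=O)[C@@H]2CC(C)(C)O[Si](CC)(CC)CC)c1 | intermediate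
29 | (3aR,5R,6R,7aR)-6-hydroxy-6-[(2E)-4-(2-hydroxy-5-methoxy-3-methylphenyl)-2-methylbut-2-en-1-yl]-5-(2-hydroxy-2-methylpropyl)-3a,7a-dimethyloctahydro-4H-inden-4-one | COc1cc(C)c(O)c(C/C=C(\C)C[C@@]2(O)C[C@@]3(C)CCC[C@@]3(C)C(=O)[C@@H]2CC(C)(C)O)c1 | target

**Totals**
Total step count: 13. Longest linear sequence: 8 steps (4, 5, 6, 7, 8, 11, 12, 13).

**Steps most likely to fail**

Step 12. The copper enolate may be silylated, or the second ketone reduced, before the ring closes. The catalyst may also fail to distinguish the two chair closures that differ only in how C5/C6 relate to the ring fusion, so that both aldols form. Fallback: from 25 the oxidation and fragmentation are run as before but ene-dione 27 is isolated. Rh-catalysed 1,4-hydrosilylation (RhCl(PPh3)3, Et3SiH) then gives the (Z)-triethylsilyl enol ether F1 regiospecifically. An intramolecular Mukaiyama aldol (TiCl4 or BF3·OEt2, CH2Cl2, −78 °C) closes the ring through an open transition state with a different facial preference and comes back to the route at 28; the two aldol diastereomers would be separated at that stage.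

Step 11. Proton transfer from the enolisable β,γ-unsaturated aldehyde to the lithium enolate, retro-aldol of the aldolate on warming, or slow addition of the hindered alkenylcerium to the crowded ketone may erode the one-flask coupling. Fallback: from 8 the trimethylsilyl enol ether F2 is made (Me3SiOTf, Et3N). A Mukaiyama aldol with 16 (BF3·OEt2, CH2Cl2, −78 °C) avoids any basic enolate and gives the β-hydroxy cyclobutanone F3, which is isolated cold. F3 is then treated separately with alkenylcerium 24 (from 20) and the route is rejoined at 25.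

Step 3. Facial discrimination by the auxiliary may be insufficient, or the keteniminium ion may be lost to ene reaction or oligomerisation, giving 8 in low enantiomeric purity. Fallback: from 4, alkylation of the dianion of propanoic acid gives 2,6-dimethylhept-6-enoic acid F4. Treatment with TsCl and Et3N in toluene at reflux forms the ketene F5, which closes by thermal intramolecular ketene–alkene [2+2] to the racemic cis ketone F6. Resolution follows through the SAMP hydrazones: the diastereomers are separated by chromatography, the hydrazone F7 of the (1R,5R)-ketone is cleaved with aqueous oxalic acid, and the route is rejoined at 8.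

**Further compounds**
F1 | step 12 | (1R,2R)-silyl enol ether: {[(1Z)-1-[(1R,2R)-2-{(4E)-6-[2-(tert-butyldimethylsilyloxy)-5-methoxy-3-methylphenyl]-4-methyl-2-oxohex-4-en-1-yl}-1,2-dimethylcyclopentyl]-4-methyl-4-(triethylsilyloxy)pent-1-en-1-yl]oxy}triethylsilane | C[C@]1(CC(=O)C/C(C)=C/Cc2cc(OC)cc(C)c2O[Si](C)(C)C(C)(C)C)CCC[C@@]1(C)/C(O[Si](CC)(CC)CC)=C/CC(C)(C)O[Si](CC)(CC)CC
F2 | step 11 | [(1,5-dimethylbicyclo[3.2.0]hept-6-en-6-yl)oxy]trimethylsilane, ring fusion as in 8 | C1[C@@]2(C)CCC[C@@]2(C)C=1O[Si](C)(C)C
F3 | step 11 | (1R,5R)-7-[(3E)-5-{2-[(tert-butyldimethylsilyl)oxy]-5-methoxy-3-methylphenyl}-1-hydroxy-3-methylpent-3-en-1-yl]-1,5-dimethylbicyclo[3.2.0]heptan-6-one (mixture at C7 and the carbinol carbon) | C1(C(O)C/C(C)=C/Cc3cc(OC)cc(C)c3O[Si](C)(C)C(C)(C)C)[C@@]2(C)CCC[C@@]2(C)C1=O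
F4 | step 3 | 2,6-dimethylhept-6-enoic acid (racemic) | CC(CCCC(C)=C)C(=O)O
F5 | step 3 | 2,6-dimethylhepta-1,6-dien-1-one (ketene, not isolated) | CC(CCCC(C)=C)=C=O
F6 | step 3 | racemic cis-1,5-dimethylbicyclo[3.2.0]heptan-6-one | CC12CCCC1(C)C(=O)C2
F7 | step 3 | (2S)-N-[(1R,5R)-1,5-dimethylbicyclo[3.2.0]heptan-6-ylidene]-2-(methoxymethyl)pyrrolidin-1-amine | C1[C@@]2(C)CCC[C@@]2(C)C1=NN3CCC[C@H]3COC
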